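Numbering: chroman O1, C2, C3, C4, C4a, C5–C8, C8a. Ring A is the benzo ring, ring B the pendant aryl ring, ring C the dihydropyran ring.
Cuts: first the five O–CH3 bonds and the saturation of a C3 isopropenyl group. Then O1–C8a and C2–C3 are cut together, giving threefold-symmetric 2,4,6-trimethoxybenzene-1,3,5-tricarbaldehyde and a 2-fluoroaryl (Z)-allylboronate. The boronate is cut at C–B/C4–H, C4–C4a, C4a–I, the acyl C–C bond and C8a–F.
Enabling feature: C8a of ring A is para to the C6 isovaleryl carbonyl and meta to O5 and O7, so an alkoxide can displace a fluoride there. C4–C3–CH(CH3)2 is a prenyl-type C5 unit, so C3 can be the γ-carbon of a 2-methylallylboronate. C2 with ring B is one of three equivalent formyl groups, and its oxygen becomes O1.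
Forward: ring A is dressed in turn (F, isovaleryl, I, dienyl, boronate) and ring B is bought complete. One operation joins the two arenes and closes ring C, then alkene saturation and global O-demethylation finish the route.
Stereochemistry: C2 (R) comes from face selection by a chiral phosphoric acid. C3 (S) comes from the Z geometry of the allylboronate through a chair transition state (syn alcohol = 2,3-trans chroman). No later step breaks a bond at C2 or C3.

Key step: step 8

Assumption: (R)-TRIP is taken to expose the Re face of the formyl group, as in the accepted model for aromatic aldehydes (if the sense were opposite, the (S)-acid would serve in the same step), and trialdehyde 11 is taken as a commercial framework monomer.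

Step 1
Reactants: 1 4-hydroxy-2,6-dimethoxybenzaldehyde
Product: 3 4-fluoro-2,6-dimethoxybenzaldehyde, via aryl fluorosulfonate 2 (not isolated)
Conditions: SO2F2 (1 atm), Me4NF (3 equiv), DMF, rt → 60 °C
Reagents that add atoms: tetramethylammonium fluoride, C[N+](C)(C)C.[F-]; sulfuryl fluoride, O=S(=O)(F)F (its SO2F group is found only in 2)
Why: Deoxyfluorination of a phenol through its aryl fluorosulfonate, in which fluoride attacks the ring carbon para to the coplanar formyl group (SNAr) and fluorosulfate leaves, a known reaction type for phenols with a para acceptor.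

Step 2
Reactants: 3 4-fluoro-2,6-dimethoxybenzaldehyde
Product: 4 (±)-1-(4-fluoro-2,6-dimethoxyphenyl)-3-methylbutan-1-ol
Conditions: i-BuMgBr (1.2 equiv), THF, −20 → 0 °C; sat. aq. NH4Cl
Reagents that add atoms: isobutylmagnesium bromide, CC(C)C[Mg]Br
Why: Grignard addition to an aromatic aldehyde, which is much faster than any attack on the C–F bond at this temperature; the new carbinol centre is racemic and is erased in step 3.

Step 3
Reactants: 4 (±)-1-(4-fluoro-2,6-dimethoxyphenyl)-3-methylbutan-1-ol
Product: 5 1-(4-fluoro-2,6-dimethoxyphenyl)-3-methylbutan-1-one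
Conditions: Dess–Martin periodinane (1.2 equiv), CH2Cl2, 0 °C → rt
Reagents that add atoms: none
Why: Dess–Martin oxidation of a secondary benzylic alcohol under non-acidic conditions that spare the electron-rich ring and the C–F bond.

Step 4
Reactants: 5 1-(4-fluoro-2,6-dimethoxyphenyl)-3-methylbutan-1-one
Product: 6 1-(4-fluoro-3-iodo-2,6-dimethoxyphenyl)-3-methylbutan-1-one
Conditions: NIS (1.05 equiv), TFA (0.3 equiv), MeCN, rt, dark
Reagents that add atoms: N-iodosuccinimide, O=C1CCC(=O)N1I
Why: Electrophilic aromatic iodination; the two open ring positions are equivalent by symmetry and each is ortho and para to a methoxy group, so only one mono-iodide can form, and it marks the future C4a next to the fluoride.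

Step 5
Reactants: 7 2-methylbut-1-en-3-yne
Product: 8 (E)-4,4,5,5-tetramethyl-2-(3-methylbuta-1,3-dien-1-yl)-1,3,2-dioxaborolane
Conditions: HBpin (1.05 equiv), Cp2ZrHCl (5 mol %), CH2Cl2, rt, closed flask
Reagents that add atoms: pinacolborane, [H]B1OC(C)(C)C(C)(C)O1
Why: Zirconium-catalysed syn hydroboration of a terminal alkyne puts boron on the terminal carbon and reacts at the alkyne ahead of the 1,1-disubstituted alkene, which fixes the E geometry.

Step 6
Reactants: 6 1-(4-fluoro-3-iodo-2,6-dimethoxyphenyl)-3-methylbutan-1-one; 8 (E)-4,4,5,5-tetramethyl-2-(3-methylbuta-1,3-dien-1-yl)-1,3,2-dioxaborolane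
Product: 9 1-{4-fluoro-2,6-dimethoxy-3-[(1E)-3-methylbuta-1,3-dien-1-yl]phenyl}-3-methylbutan-1-one
Conditions: Pd(dppf)Cl2 (5 mol %), K3PO4 (2 equiv), dioxane/H2O, 70 °C
Reagents that add atoms: none
Why: Suzuki–Miyaura coupling in which zerovalent palladium inserts into C–I only (C–F is inert) and the alkenylboronate transfers with retention of its E geometry, forming C4–C4a.

Step 7
Reactants: 9 1-{4-fluoro-2,6-dimethoxy-3-[(1E)-3-methylbuta-1,3-dien-1-yl]phenyl}-3-methylbutan-1-one
Product: 10 1-{4-fluoro-2,6-dimethoxy-3-[(2Z)-3-methyl-4-(4,4,5,5-tetramethyl-1,3,2-dioxaborolan-2-yl)but-2-en-1-yl]phenyl}-3-methylbutan-1-one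
Conditions: Ni(cod)2 (5 mol %), PCy3 (5 mol %), HBpin (1.1 equiv), toluene, rt
Reagents that add atoms: pinacolborane, [H]B1OC(C)(C)C(C)(C)O1
Why: Nickel-catalysed 1,4-hydroboration of a 1,3-diene, in which the diene binds zerovalent nickel in its s-cis form, hydrogen goes to the aryl-bearing terminus (C4) and boron to the unhindered CH2 terminus, so the two former termini end up cis on the new trisubstituted double bond (Z), while the doubly ortho-substituted ketone and the C–F bond should not react with HBpin at room temperature.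

Step 8
Reactants: 10 1-{4-fluoro-2,6-dimethoxy-3-[(2Z)-3-methyl-4-(4,4,5,5-tetramethyl-1,3,2-dioxaborolan-2-yl)but-2-en-1-yl]phenyl}-3-methylbutan-1-one; 11 2,4,6-trimethoxybenzene-1,3,5-tricarbaldehyde
Product: 14 5-[(2R,3S)-5,7-dimethoxy-6-(3-methylbutanoyl)-3-(prop-1-en-2-yl)-3,4-dihydro-2H-chromen-2-yl]-2,4,6-trimethoxybenzene-1,3-dicarbaldehyde, via pinacol borate 12 (not isolated), via potassium alkoxide 13 (not isolated)
Conditions: 11 (1.5 equiv), (R)-TRIP [(R)-3,3′-bis(2,4,6-triisopropylphenyl)-1,1′-binaphthyl-2,2′-diyl hydrogen phosphate, 10 mol %], 4 Å MS, toluene, −30 °C → rt; then DMF (dilution to 0.01 M), KOt-Bu (1.2 equiv), 0 → 40 °C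
Reagents that add atoms: potassium tert-butoxide, CC(C)(C)[O-].[K+] (its potassium is found only in 13)
Why: Proposed new method: the chiral phosphoric acid binds a pinacol oxygen of 10 and the formyl C–H of 11, C3 (the γ-carbon of the allylboronate) adds to one of the three equivalent formyl groups through a closed six-membered chair transition state to give borate 12, KOt-Bu then takes the boron away as t-BuOBpin, and the freed alkoxide 13 adds through its oxygen to C8a and expels fluoride (addition–elimination via a Meisenheimer adduct), so that C2–C3 and O1–C8a arise in one flask and the aldehyde C=O ends up as C2–O1 of ring C. The closest known reaction types are the phosphoric-acid-catalysed allyl- and crotylboration of aromatic aldehydes with pinacol boronates and the domino carbonyl-addition/SNAr annulations of 2-fluoroaryl compounds; only their fusion into one formal [4+2] annulation, with alkoxide release from the borate by ligand exchange at boron, is new. Ring C closes by a 6-exo-trig-type attack of the tethered alkoxide on C8a, the C8a=C8 π bond lying outside the forming ring. C2 (R) is controlled by the catalyst, which lets the allyl unit reach the Re face of the formyl group with ring B equatorial, and C3 (S) by the Z double bond of 10, which holds CH2–ring A axial in the chair and so gives the syn alcohol, the precursor of the 2,3-trans chroman; the SNAr leaves the C2–O bond intact and cannot scramble either centre. The step needs single addition (secured by excess 11 and by the lower electrophilicity and greater bulk of 12), attack at C8a and not at C5 (fluoride is much the better nucleofuge than methoxide, and C8a is para to the C6 carbonyl and meta to both methoxy groups) and ring closure ahead of aldol, hydride-transfer or methoxy-exchange reactions of the carbonyl-rich partners (secured by high dilution, which disfavours every intermolecular path).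

Step 9
Reactants: 14 5-[(2R,3S)-5,7-dimethoxy-6-(3-methylbutanoyl)-3-(prop-1-en-2-yl)-3,4-dihydro-2H-chromen-2-yl]-2,4,6-trimethoxybenzene-1,3-dicarbaldehyde
Product: 15 5-[(2R,3S)-5,7-dimethoxy-6-(3-methylbutanoyl)-3-(propan-2-yl)-3,4-dihydro-2H-chromen-2-yl]-2,4,6-trimethoxybenzene-1,3-dicarbaldehyde
Conditions: H2 (4 atm), RhCl(PPh3)3 (10 mol %), toluene/EtOH, rt
Reagents that add atoms: none
Why: Homogeneous hydrogenation with RhCl(PPh3)3 selects the 1,1-disubstituted alkene, leaves the hindered formyl groups, the ketone and the benzylic C2–O1 bond alone at room temperature, and does not migrate the double bond toward C3, so the C3 configuration is kept.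

Step 10
Reactants: 15 5-[(2R,3S)-5,7-dimethoxy-6-(3-methylbutanoyl)-3-(propan-2-yl)-3,4-dihydro-2H-chromen-2-yl]-2,4,6-trimethoxybenzene-1,3-dicarbaldehyde
Product: 16 5-[(2R,3S)-5,7-dihydroxy-6-(3-methylbutanoyl)-3-(propan-2-yl)-3,4-dihydro-2H-chromen-2-yl]-2,4,6-trihydroxybenzene-1,3-dicarbaldehyde (CNP0551232.1)
Conditions: BBr3 (12 equiv), CH2Cl2, −78 → 0 °C; then ice water
Reagents that add atoms: none
Why: Boron tribromide cleavage of aryl methyl ethers, all five of which sit ortho to a carbonyl group (chelation help), whereas O1 is a weakly basic vinylogous ester oxygen para to the ketone and ring B with its Lewis-acid-bound formyl groups should not support ionisation at C2, so ring C and both stereocentres should persist.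

Compound list
1 | 4-hydroxy-2,6-dimethoxybenzaldehyde | COc1cc(O)cc(OC)c1C=O | starting material
2 | 4-formyl-3,5-dimethoxyphenyl fluorosulfonate | COc1cc(OS(=O)(=O)F)cc(OC)c1C=O | intermediate (not isolated)
3 | 4-fluoro-2,6-dimethoxybenzaldehyde | COc1cc(F)cc(OC)c1C=O | intermediate
4 | (±)-1-(4-fluoro-2,6-dimethoxyphenyl)-3-methylbutan-1-ol | COc1cc(F)cc(OC)c1C(O)CC(C)C | intermediate
5 | 1-(4-fluoro-2,6-dimethoxyphenyl)-3-methylbutan-1-one | COc1cc(F)cc(OC)c1C(=O)CC(C)C | intermediate
6 | 1-(4-fluoro-3-iodo-2,6-dimethoxyphenyl)-3-methylbutan-1-one | COc1cc(F)c(I)c(OC)c1C(=O)CC(C)C | intermediate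
7 | 2-methylbut-1-en-3-yne | C=C(C)C#C | starting material
8 | (E)-4,4,5,5-tetramethyl-2-(3-methylbuta-1,3-dien-1-yl)-1,3,2-dioxaborolane | C=C(C)/C=C/B1OC(C)(C)C(C)(C)O1 | intermediate
9 | 1-{4-fluoro-2,6-dimethoxy-3-[(1E)-3-methylbuta-1,3-dien-1-yl]phenyl}-3-methylbutan-1-one | COc1cc(F)c(/C=C/C(C)=C)c(OC)c1C(=O)CC(C)C | intermediate
10 | 1-{4-fluoro-2,6-dimethoxy-3-[(2Z)-3-methyl-4-(pinacolatoboryl)but-2-en-1-yl]phenyl}-3-methylbutan-1-one | COc1cc(F)c(C/C=C(C)\CB2OC(C)(C)C(C)(C)O2)c(OC)c1C(=O)CC(C)C | intermediate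
11 | 2,4,6-trimethoxybenzene-1,3,5-tricarbaldehyde | COc1c(C=O)c(OC)c(C=O)c(OC)c1C=O | starting material
12 | pinacol borate of (1R,2S)-1-(3,5-diformyl-2,4,6-trimethoxyphenyl)-2-{[6-fluoro-2,4-dimethoxy-3-(3-methylbutanoyl)phenyl]methyl}-3-methylbut-3-en-1-ol | CC(C)CC(=O)c1c(OC)cc(F)c(c1OC)C[C@@H](C(C)=C)[C@H](c1c(OC)c(C=O)c(OC)c(C=O)c1OC)OB1OC(C)(C)C(C)(C)O1 | intermediate (not isolated)
13 | potassium (1R,2S)-1-(3,5-diformyl-2,4,6-trimethoxyphenyl)-2-{[6-fluoro-2,4-dimethoxy-3-(3-methylbutanoyl)phenyl]methyl}-3-methylbut-3-en-1-olate | CC(C)CC(=O)c1c(OC)cc(F)c(c1OC)C[C@@H](C(C)=C)[C@H](c1c(OC)c(C=O)c(OC)c(C=O)c1OC)[O-].[K+] | intermediate (not isolated)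
14 | 5-[(2R,3S)-5,7-dimethoxy-6-(3-methylbutanoyl)-3-(prop-1-en-2-yl)-3,4-dihydro-2H-chromen-2-yl]-2,4,6-trimethoxybenzene-1,3-dicarbaldehyde | CC(C)CC(=O)c1c(OC)cc2c(c1OC)C[C@@H](C(C)=C)[C@H](c1c(OC)c(C=O)c(OC)c(C=O)c1OC)O2 | intermediate
15 | 5-[(2R,3S)-5,7-dimethoxy-6-(3-methylbutanoyl)-3-(propan-2-yl)-3,4-dihydro-2H-chromen-2-yl]-2,4,6-trimethoxybenzene-1,3-dicarbaldehyde | CC(C)CC(=O)c1c(OC)cc2c(c1OC)C[C@@H](C(C)C)[C@H](c1c(OC)c(C=O)c(OC)c(C=O)c1OC)O2 | intermediate
16 | 5-[(2R,3S)-5,7-dihydroxy-6-(3-methylbutanoyl)-3-(propan-2-yl)-3,4-dihydro-2H-chromen-2-yl]-2,4,6-trihydroxybenzene-1,3-dicarbaldehyde | CC(C)CC(=O)c1c(O)cc2c(c1O)C[C@@H](C(C)C)[C@H](c1c(O)c(C=O)c(O)c(C=O)c1O)O2 | target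

Total step count: 10. Longest linear sequence: 9 steps (1, 2, 3, 4, 6, 7, 8, 9, 10).

Steps most likely to fail

First, step 8. The alkoxide stage may be diverted by base-induced reactions of the two remaining formyl groups, the excess trialdehyde and the enolisable ketone (aldol addition, hydride transfer, exchange of activated methoxy groups). Displacement of fluoride may also be slow, because the ketone is twisted out of conjugation by its two ortho methoxy groups. Double allylation or weak facial selectivity at the doubly ortho-substituted aldehyde would also lower the outcome. The fallback uses known chemistry only, sets out from 10 and 11 and comes back at 14. The phosphoric-acid-catalysed allylboration is run alone and worked up hydrolytically to give the free homoallylic alcohol F1, which is separated from excess 11. Both formyl groups are masked with HC(OMe)3, PPTS and MeOH as the bis(dimethyl acetal) F2. Ring closure is then an ordinary intramolecular SNAr of a γ-(2-fluoroaryl) alkoxide (NaH, DMF, 60 °C) to the chroman bis(dimethyl acetal) F3. Dilute HCl in THF returns 14.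

Second, step 7. Nickel hydride or borane species may reduce the aryl ketone, boron may be delivered to the benzylic terminus, or the Z geometry may erode by a borotropic shift on handling. The fallback reorders the redox steps so that no ketone is present during the hydroboration; it sets out from 4 and comes back at 10. Alcohol 4 is iodinated without acid (NIS, MeCN) to the iodo alcohol F4. Coupling with 8 under the conditions of step 6 gives the dienyl alcohol F5. Ni(cod)2, PCy3 and HBpin (2.2 equiv) first cap the hydroxyl group and then add 1,4 to give the O-borylated allylboronate F6. Aqueous work-up releases the hydroxy allylboronate F7, and Dess–Martin oxidation buffered with pyridine gives 10.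

Third, step 10. The Lewis acid may ionise the benzylic C2–O1 bond. That would cause epimerisation at C2 or reclosure onto O5. Cleavage of the second methoxy group next to the ketone may stay incomplete, or the formyl groups may be attacked by bromide. The fallback changes the protecting groups so that the end game is neutral; it sets out from 6 and comes back at 16.
- BBr3 converts 6 into the iodoresorcinol ketone F8, and BnBr, K2CO3 and DMF give the bis(benzyl ether) F9.
- The same coupling with 8 and the same 1,4-hydroboration give the benzyl-protected diene F10 and the benzyl-protected (Z)-allylboronate F11.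
- Commercial 2,4,6-trihydroxybenzene-1,3,5-tricarbaldehyde is O-benzylated (BnBr, K2CO3, DMF) to the tris(benzyloxy) trialdehyde F12.
- The annulation of F11 with F12 runs as in step 8 through the borate F13 and the potassium alkoxide F14 to the pentabenzyl isopropenyl chroman F15.
- RhCl(PPh3)3 and H2 give the pentabenzyl isopropyl chroman F16.
- Hydrogenolysis (H2, Pd/C, EtOAc, rt) removes all five benzyl groups to give 16.

Further compounds
F1 | step 8 | (1R,2S)-1-(3,5-diformyl-2,4,6-trimethoxyphenyl)-2-{[6-fluoro-2,4-dimethoxy-3-(3-methylbutanoyl)phenyl]methyl}-3-methylbut-3-en-1-ol | CC(C)CC(=O)c1c(OC)cc(F)c(c1OC)C[C@@H](C(C)=C)[C@H](c1c(OC)c(C=O)c(OC)c(C=O)c1OC)O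
F2 | step 8 | bis(dimethyl acetal) of F1 | CC(C)CC(=O)c1c(OC)cc(F)c(c1OC)C[C@@H](C(C)=C)[C@H](c1c(OC)c(C(OC)OC)c(OC)c(C(OC)OC)c1OC)O
F3 | step 8 | bis(dimethyl acetal) of 14 | CC(C)CC(=O)c1c(OC)cc2c(c1OC)C[C@@H](C(C)=C)[C@H](c1c(OC)c(C(OC)OC)c(OC)c(C(OC)OC)c1OC)O2
F4 | step 7 | (±)-1-(4-fluoro-3-iodo-2,6-dimethoxyphenyl)-3-methylbutan-1-ol | COc1cc(F)c(I)c(OC)c1C(O)CC(C)C
F5 | step 7 | (±)-1-{4-fluoro-2,6-dimethoxy-3-[(1E)-3-methylbuta-1,3-dien-1-yl]phenyl}-3-methylbutan-1-ol | COc1cc(F)c(/C=C/C(C)=C)c(OC)c1C(O)CC(C)C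
F6 | step 7 | O-pinacolboryl derivative of F7 (not isolated) | COc1cc(F)c(C/C=C(C)\CB2OC(C)(C)C(C)(C)O2)c(OC)c1C(CC(C)C)OB1OC(C)(C)C(C)(C)O1
F7 | step 7 | (±)-1-{4-fluoro-2,6-dimethoxy-3-[(2Z)-3-methyl-4-(pinacolatoboryl)but-2-en-1-yl]phenyl}-3-methylbutan-1-ol | COc1cc(F)c(C/C=C(C)\CB2OC(C)(C)C(C)(C)O2)c(OC)c1C(O)CC(C)C
F8 | step 10 | 1-(4-fluoro-2,6-dihydroxy-3-iodophenyl)-3-methylbutan-1-one | CC(C)CC(=O)c1c(O)cc(F)c(I)c1O
F9 | step 10 | 1-[2,6-bis(benzyloxy)-4-fluoro-3-iodophenyl]-3-methylbutan-1-one | CC(C)CC(=O)c1c(OCc2ccccc2)cc(F)c(I)c1OCc1ccccc1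
F10 | step 10 | 1-{2,6-bis(benzyloxy)-4-fluoro-3-[(1E)-3-methylbuta-1,3-dien-1-yl]phenyl}-3-methylbutan-1-one | CC(C)CC(=O)c1c(OCc2ccccc2)cc(F)c(/C=C/C(C)=C)c1OCc1ccccc1
F11 | step 10 | 1-{2,6-bis(benzyloxy)-4-fluoro-3-[(2Z)-3-methyl-4-(pinacolatoboryl)but-2-en-1-yl]phenyl}-3-methylbutan-1-one | CC(C)CC(=O)c1c(OCc2ccccc2)cc(F)c(C/C=C(C)\CB2OC(C)(C)C(C)(C)O2)c1OCc1ccccc1
F12 | step 10 | 2,4,6-tris(benzyloxy)benzene-1,3,5-tricarbaldehyde | O=Cc1c(OCc2ccccc2)c(C=O)c(OCc2ccccc2)c(C=O)c1OCc1ccccc1
F13 | step 10 | pinacol borate of the (1R,2S)-homoallylic alcohol from F11 and F12 (not isolated) | CC(C)CC(=O)c1c(OCc2ccccc2)cc(F)c(c1OCc1ccccc1)C[C@@H](C(C)=C)[C@H](c1c(OCc2ccccc2)c(C=O)c(OCc2ccccc2)c(C=O)c1OCc1ccccc1)OB1OC(C)(C)C(C)(C)O1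
F14 | step 10 | potassium alkoxide from F13 (not isolated) | CC(C)CC(=O)c1c(OCc2ccccc2)cc(F)c(c1OCc1ccccc1)C[C@@H](C(C)=C)[C@H](c1c(OCc2ccccc2)c(C=O)c(OCc2ccccc2)c(C=O)c1OCc1ccccc1)[O-].[K+]
F15 | step 10 | 5-[(2R,3S)-5,7-bis(benzyloxy)-6-(3-methylbutanoyl)-3-(prop-1-en-2-yl)-3,4-dihydro-2H-chromen-2-yl]-2,4,6-tris(benzyloxy)benzene-1,3-dicarbaldehyde | CC(C)CC(=O)c1c(OCc3ccccc3)cc2c(c1OCc1ccccc1)C[C@@H](C(C)=C)[C@H](c1c(OCc3ccccc3)c(C=O)c(OCc3ccccc3)c(C=O)c1OCc1ccccc1)O2
F16 | step 10 | 5-[(2R,3S)-5,7-bis(benzyloxy)-6-(3-methylbutanoyl)-3-(propan-2-yl)-3,4-dihydro-2H-chromen-2-yl]-2,4,6-tris(benzyloxy)benzene-1,3-dicarbaldehyde | CC(C)CC(=O)c1c(OCc3ccccc3)cc2c(c1OCc1ccccc1)C[C@@H](C(C)C)[C@H](c1c(OCc3ccccc3)c(C=O)c(OCc3ccccc3)c(C=O)c1OCc1ccccc1)O2
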